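## The problem

The target is a planar, achiral flavone. It has no stereocentre, so the whole difficulty lies in placing and differentiating seven oxygen substituents. Ring A is substituted at every position but C6 (C5–OH, C7–OMe, C8–OMe, fused to the pyrone through C4a and C8a). This 5,7,8-pattern is isomeric with the 5,6,7-pattern and can pass into it by opening and reclosure of ring C (Wessely–Moser rearrangement) under the strongly acidic conditions normally used to unmask a 5-hydroxyl. Three hydroxyls (C5, C2', C4') must end free beside four methyl ethers (C3, C7, C8, C5'); in ring A the free one is the chelated C5–OH, which classical routes reach only by a late selective demethylation. Ring C carries an enol methyl ether at C3, and ring B an oxygen at C2' ortho to the C2–C1' bond, so the two ring B phenols should travel as benzyl ethers and be freed under neutral conditions.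

The feature that opens the plan is the following. Ring A carries its oxygens at C5 and C8 para to each other as a hydroquinone monomethyl ether (C5–OH, C8–OMe), with C7–OMe and C6–H between them, and it shares the C4a–C8a bond with the 4-pyranone ring C. This is the pattern delivered by thermal ring expansion of a 4-alkenyl-3,4-dimethoxycyclobut-2-enone. C5, C6, C7 and C8 map onto the four carbons of 3-methoxycyclobut-3-ene-1,2-dione, C4a and C8a onto the C5=C6 double bond of a 2-aryl-3-methoxy-4-pyranone, and the hydroxyl born from the ketene carbonyl is C5–OH, the only one in ring A that must stay free.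

## Retrosynthesis

**19 to 18.** The two O–CH2Ph bonds at C2' and C4' are cut. Acetal or silyl protection would need acid or fluoride at the end and would be less safe towards lithium amides and 110 °C; benzyl ethers stand every step and leave under neutral hydrogenolysis. Precursor 18 differs from 19 only by the two benzyl groups. The forward step must cleave them without reducing the pyrone C2=C3 bond.

**18 to 9 and 12.** The C5–C4a and C8–C8a bonds of ring A are cut, together with the O–CH3 bond at C8. C5 to C8 return to cyclobutenedione 12, and C4a/C8a become the C5=C6 double bond of pyranone 9. The neighbouring cuts (O1–C2/C2–C3, or C2–C1' at the chromone stage) leave ring A as a pentasubstituted benzene whose C5 oxygen must be told apart from the others later. This cut removes ring A altogether and returns C5–OH free by mechanism. The precursors are a monocyclic pyranone and a five-carbon dione. The forward reaction needs: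
- lithiation of 9 at C6 (13);
- addition to the carbonyl of 12 that lies next to the methoxy-bearing carbon (14);
- O-methylation (15);
- ring opening with the methoxy group turning outward (16);
- closure onto pyranone C5 (17) and tautomerization to 18.

**9 to 7 and 5.** The bond between pyranone C2 and C1' of ring B is cut. Building the pyranone ring from an aryl ketone would take several steps and repeat the classical logic. Here the C2–H bond of 7, flanked by the ring oxygen and the C3 methoxy group, is zincated (8) and coupled with aryl iodide 5. The precursors are a C6 pyranone and a simple iodoarene. The forward reaction needs selectivity for C2–H over C6–H and a coupling that tolerates an ortho-benzyloxy group.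

**12 to 10, and 7 to 6.** In 12 the vinylic C–H is exchanged for C–OMe, which leads to dimethyl squarate 10; forward, hydride adds to one carbonyl (11) and acid transposes the carbonyl with loss of methanol. In 7 the O–CH3 bond is cut, giving pyromeconic acid 6. Both precursors are commercial; the forward steps need only mono-reduction and O-alkylation of an enol.

**5 to 4 to 3 to 1.** The C–I bond is cut (the position is para to one benzyloxy and ortho to the other), then the O–benzyl bond, then the aryl C–O bond (Baeyer–Villiger oxidation of an aldehyde). This traces ring B to commercial 3-(benzyloxy)-4-methoxybenzaldehyde 1, in which the methoxy/benzyloxy differentiation is already present. The forward steps ask for aryl migration in an electron-rich aldehyde and for iodination at the single doubly activated, unhindered position.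

## Roads not taken

**Alternative 1:** (the most obvious) cut O1–C2 and C2–C3. The forward key step is O-aroylation of 1-(2-hydroxy-3,4,6-trimethoxyphenyl)-2-methoxyethan-1-one A1, Baker–Venkataraman acyl shift to diketone A2, and acid cyclodehydration to the 5-O-methyl flavone A3, followed by cleavage of the C5 methyl ether and the benzyl ethers to 19.
- A1 is a pentasubstituted benzene whose one free phenol must be chosen between two ortho-methoxy groups.
- The C5 hydroxyl is freed only at the end, by a Lewis acid acting on a substrate with four other methyl ethers, in the very pattern that can isomerize through ring C opening.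
- The ring A side is long and linear. The chosen plan replaces these selectivity problems by connectivity and yields C5–OH free directly.

**Alternative 2:** cut O1–C2 and the C3–O bond. The forward key step is Algar–Flynn–Oyamada oxidative cyclization of chalcone A5 (from acetophenone A4 by Claisen–Schmidt condensation) to flavonol A6, then 3-O-methylation to A3 and deprotection.
- The methoxy group ortho to the carbonyl in A5 (the future C5–OMe) twists the enone and is known to divert this oxidation towards five-membered closure, giving aurone A7.
- The sequence adds a separate methylation and still ends with the selective C5 demethylation of A3.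
- The chosen plan has no oxidative ring closure and no late demethylation.

**Alternative 3:** cut C2–C1' at the chromone stage. The forward key step is C2–H zincation of 3,5,7,8-tetramethoxy-4H-chromen-4-one A8 and Negishi coupling with 5 to give A3.
- This is convergent, but A8 must itself be made from A1, so the ring A problem is only moved.
- C6–H of A8 lies between two methoxy groups and is a second acidic site.
- The C5 demethylation remains. The chosen plan uses the same C–H arylation one stage earlier, on pyranone 7 where only pyranone C–H bonds compete, and then builds ring A with its substituents already differentiated.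

Key step: step 7

Remark on the chemistry: TMP stands for 2,2,6,6-tetramethylpiperidin-1-yl; TMPZnCl·LiCl and LiTMP are taken as pre-formed, titrated THF solutions. Compounds 14, 15 and 17 are racemic, their single stereocentre disappears on aromatization, and the target has none.

## Route

Step 1
Reactants: 1 3-(benzyloxy)-4-methoxybenzaldehyde
Product: 3 3-(benzyloxy)-4-methoxyphenol, via aryl formate 2 (not isolated)
Conditions: mCPBA, CH2Cl2, 0 to 25 °C; NaHCO3 wash; then K2CO3 (cat.), MeOH, 25 °C
Reagents that add atoms: meta-chloroperoxybenzoic acid (mCPBA), O=C(OO)c1cccc(Cl)c1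
Why: Baeyer–Villiger (Dakin-type) oxidation of an electron-rich benzaldehyde: the para-methoxyaryl group migrates in the Criegee intermediate to give formate 2, which mild methanolysis cleaves to phenol 3; the benzyl ether is inert to both reagents.

Step 2
Reactants: 3 3-(benzyloxy)-4-methoxyphenol
Product: 4 2,4-bis(benzyloxy)-1-methoxybenzene
Conditions: BnBr, K2CO3, DMF, 60 °C
Reagents that add atoms: benzyl bromide, BrCc1ccccc1
Why: Williamson ether synthesis on the phenoxide; both future ring B hydroxyls are now benzyl ethers that stand amide bases, palladium coupling and heat.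

Step 3
Reactants: 4 2,4-bis(benzyloxy)-1-methoxybenzene
Product: 5 1,5-bis(benzyloxy)-2-iodo-4-methoxybenzene
Conditions: NIS, CF3CO2H (cat.), MeCN, 0 to 25 °C
Reagents that add atoms: N-iodosuccinimide, O=C1CCC(=O)N1I
Why: Electrophilic aromatic iodination; the position attacked is para to one benzyloxy group and ortho to the other, whereas the position between the two benzyloxy groups is hindered and the one next to the methoxy group is activated by a single ether only.

Step 4
Reactants: 6 3-hydroxy-4H-pyran-4-one (pyromeconic acid)
Product: 7 3-methoxy-4H-pyran-4-one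
Conditions: MeI, K2CO3, acetone, reflux
Reagents that add atoms: iodomethane, CI
Why: Williamson O-alkylation of the acidic enolic hydroxyl; the pyranone carbonyl oxygen is not alkylated by iodomethane under carbonate conditions.

Step 5
Reactants: 7 3-methoxy-4H-pyran-4-one; 5 1,5-bis(benzyloxy)-2-iodo-4-methoxybenzene
Product: 9 2-[2,4-bis(benzyloxy)-5-methoxyphenyl]-3-methoxy-4H-pyran-4-one, via pyranon-2-ylzinc chloride 8 (not isolated)
Conditions: TMPZnCl·LiCl, THF, 25 °C; then 5, Pd(OAc)2 (2 mol %), SPhos (4 mol %), THF, 50 °C
Reagents that add atoms: none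
Why: Directed deprotonative zincation followed by Negishi coupling: C2–H of 7 is flanked by the ring oxygen and the C3 methoxy group (inductive acidification and coordination of the amide base), so it should be metalated in preference to C6–H, and without a Lewis acid on the carbonyl C5–H is not engaged. Pd(OAc)2/SPhos is suited to electron-rich ortho-alkoxy aryl iodides.

Step 6
Reactants: 10 3,4-dimethoxycyclobut-3-ene-1,2-dione (dimethyl squarate)
Product: 12 3-methoxycyclobut-3-ene-1,2-dione, via hydroxycyclobutenone 11 (not isolated)
Conditions: LiAlH(OtBu)3, THF, −78 to −20 °C; then 12 M HCl, CH2Cl2, 25 °C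
Reagents that add atoms: water, O
Why: Hindered hydride adds once, 1,2, to a squarate carbonyl to give 11; acid then ionizes the allylic hydroxyl with help from the vinylogous methoxy group, water adds to the oxocarbenium carbon and methanol is lost, the known 1,3-carbonyl transposition of squarate adducts to 3-alkoxycyclobutenediones.

Step 7
Reactants: 9 2-[2,4-bis(benzyloxy)-5-methoxyphenyl]-3-methoxy-4H-pyran-4-one; 12 3-methoxycyclobut-3-ene-1,2-dione
Product: 18 2-[2,4-bis(benzyloxy)-5-methoxyphenyl]-5-hydroxy-3,7,8-trimethoxy-4H-chromen-4-one, via 6-lithiopyranone 13 (not isolated), via lithium alkoxide 14 (not isolated), via methoxycyclobutenone 15 (not isolated), via dienylketene 16 (not isolated), via 4aH-dienone 17 (not isolated)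
Conditions: LiTMP, THF, −78 °C; 12, −78 °C; MeOTf, −78 to 0 °C; aqueous work-up; crude 15 in toluene, 110 °C
Reagents that add atoms: methyl trifluoromethanesulfonate (MeOTf), COS(=O)(=O)C(F)(F)F
Why: LiTMP should remove C6–H of 9, the only C–H next to the ring oxygen once C2 carries the aryl group and the most acidic one when no Lewis acid sits on the carbonyl, to give 13. 13 should add 1,2 to the carbonyl of 12 that is flanked by the methoxy-bearing carbon, because the other carbonyl is deactivated as a vinylogous ester, and MeOTf caps alkoxide 14 as the tertiary methyl ether 15. On heating, 15 undergoes conrotatory 4π electrocyclic ring opening in which the donor methoxy group on the sp3 carbon rotates outward and the pyranonyl group inward, so that dienylketene 16 has the (Z) geometry needed for closure. Ring A is then closed by a thermal disrotatory 6π electrocyclization that joins the ketene carbon to pyranone C5, and dienone 17, a β-dicarbonyl C–H acid, tautomerizes to phenol 18 with gain of aromaticity and of the hydrogen bond from C5–OH to C4=O. The closest known reaction type is the Moore rearrangement of 4-aryl- and 4-alkenyl-4-alkoxy(hydroxy)cyclobutenones made from 3-alkoxycyclobutenediones, which gives 2-alkoxyhydroquinone monoethers with hydrogen on the neighbouring carbon, as needed here for C6–H, C7–OMe, C8–OMe and C5–OH. No stereocentre is carried on: the quaternary carbon of 14 and 15 and C4a of 17 are racemic and become sp2 centres of 18. The selectivities needed are the site of lithiation, the choice of carbonyl in 12 and the sense of torquoselectivity; they are secured by the aryl block at C2, by the vinylogous ester deactivation and by the outward preference of oxygen donors, and once 15 is formed every ring A substituent is fixed by connectivity.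

Step 8
Reactants: 18 2-[2,4-bis(benzyloxy)-5-methoxyphenyl]-5-hydroxy-3,7,8-trimethoxy-4H-chromen-4-one
Product: 19 5,2',4'-trihydroxy-3,7,8,5'-tetramethoxyflavone
Conditions: H2 (1 atm), 10% Pd/C, EtOAc/MeOH, 25 °C
Reagents that add atoms: none
Why: Heterogeneous hydrogenolysis of the two aryl benzyl ethers; the aryl and enol methyl ethers and the tetrasubstituted C2=C3 bond of the vinylogous ester should not be reduced at 1 atm and ambient temperature, and the neutral medium avoids opening of ring C.

## Compound list

1 | 3-(benzyloxy)-4-methoxybenzaldehyde | COc1ccc(C=O)cc1OCc1ccccc1 | starting material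
2 | 3-(benzyloxy)-4-methoxyphenyl formate | COc1ccc(OC=O)cc1OCc1ccccc1 | intermediate
3 | 3-(benzyloxy)-4-methoxyphenol | COc1ccc(O)cc1OCc1ccccc1 | intermediate
4 | 2,4-bis(benzyloxy)-1-methoxybenzene | COc1ccc(OCc2ccccc2)cc1OCc1ccccc1 | intermediate
5 | 1,5-bis(benzyloxy)-2-iodo-4-methoxybenzene | COc1cc(I)c(OCc2ccccc2)cc1OCc1ccccc1 | intermediate
6 | 3-hydroxy-4H-pyran-4-one (pyromeconic acid) | O=c1ccocc1O | starting material
7 | 3-methoxy-4H-pyran-4-one | COc1coccc1=O | intermediate
8 | chloro(3-methoxy-4-oxo-4H-pyran-2-yl)zinc, LiCl complex | COc1c([Zn]Cl)occc1=O | intermediate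
9 | 2-[2,4-bis(benzyloxy)-5-methoxyphenyl]-3-methoxy-4H-pyran-4-one | COc1cc(-c2occc(=O)c2OC)c(OCc2ccccc2)cc1OCc1ccccc1 | intermediate
10 | 3,4-dimethoxycyclobut-3-ene-1,2-dione (dimethyl squarate) | COC1=C(OC)C(=O)C1=O | starting material
11 | 4-hydroxy-2,3-dimethoxycyclobut-2-en-1-one (racemic) | COC1=C(OC)C(O)C1=O | intermediate
12 | 3-methoxycyclobut-3-ene-1,2-dione | COC1=CC(=O)C1=O | intermediate
13 | {6-[2,4-bis(benzyloxy)-5-methoxyphenyl]-5-methoxy-4-oxo-4H-pyran-2-yl}lithium | COc1cc(-c2oc([Li])cc(=O)c2OC)c(OCc2ccccc2)cc1OCc1ccccc1 | intermediate
14 | lithium 1-{6-[2,4-bis(benzyloxy)-5-methoxyphenyl]-5-methoxy-4-oxo-4H-pyran-2-yl}-2-methoxy-4-oxocyclobut-2-en-1-olate (racemic) | COC1=CC(=O)C1([O-])c1cc(=O)c(OC)c(-c2cc(OC)c(OCc3ccccc3)cc2OCc2ccccc2)o1.[Li+] | intermediate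
15 | 2-[2,4-bis(benzyloxy)-5-methoxyphenyl]-6-(1,2-dimethoxy-4-oxocyclobut-2-en-1-yl)-3-methoxy-4H-pyran-4-one (racemic) | COC1=CC(=O)C1(OC)c1cc(=O)c(OC)c(-c2cc(OC)c(OCc3ccccc3)cc2OCc2ccccc2)o1 | intermediate
16 | 2-[2,4-bis(benzyloxy)-5-methoxyphenyl]-6-[(1Z)-1,2-dimethoxy-4-oxobuta-1,3-dien-1-yl]-3-methoxy-4H-pyran-4-one | O=C=C/C(OC)=C(/OC)c1cc(=O)c(OC)c(-c2cc(OC)c(OCc3ccccc3)cc2OCc2ccccc2)o1 | intermediate
17 | 2-[2,4-bis(benzyloxy)-5-methoxyphenyl]-3,7,8-trimethoxy-4aH-chromene-4,5-dione (racemic) | COC1=CC(=O)C2C(=O)C(OC)=C(-c3cc(OC)c(OCc4ccccc4)cc3OCc3ccccc3)OC2=C1OC | intermediate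
18 | 2-[2,4-bis(benzyloxy)-5-methoxyphenyl]-5-hydroxy-3,7,8-trimethoxy-4H-chromen-4-one | COc1cc(-c2oc3c(OC)c(OC)cc(O)c3c(=O)c2OC)c(OCc2ccccc2)cc1OCc1ccccc1 | intermediate
19 | 5,2',4'-trihydroxy-3,7,8,5'-tetramethoxyflavone | COc1cc(-c2oc3c(OC)c(OC)cc(O)c3c(=O)c2OC)c(O)cc1O | target

## Step count and least certain steps

Total steps: 8. Longest linear sequence: 6 steps (steps 1, 2, 3, 5, 7, 8 from compound 1).

**Step 7 (key step).** Several things may go wrong:
- loss of site selectivity in the deprotonation of 9, or self-addition of the lithiated pyranone to unreacted 9;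
- proton transfer from the vinylic C–H of 12, or attack at its vinylogous ester carbon, instead of 1,2-addition;
- methylation of the basic pyranone carbonyl oxygen by MeOTf;
- slow electrocyclization onto the electron-poor pyranone double bond.

The fallback sets out from 9. Zincation with TMPZnCl·LiCl and an iodine quench should give 2-[2,4-bis(benzyloxy)-5-methoxyphenyl]-6-iodo-3-methoxy-4H-pyran-4-one F1, in which the site is fixed. Iodine–magnesium exchange with iPrMgCl·LiCl at −78 °C and addition to 12 should give the isolable tertiary alcohol 2-[2,4-bis(benzyloxy)-5-methoxyphenyl]-6-(1-hydroxy-2-methoxy-4-oxocyclobut-2-en-1-yl)-3-methoxy-4H-pyran-4-one F2. Thermolysis of F2 in toluene under argon should give the hydroquinone 2-[2,4-bis(benzyloxy)-5-methoxyphenyl]-5,8-dihydroxy-3,7-dimethoxy-4H-chromen-4-one F3. One equivalent of MeI with K2CO3 should then methylate only the C8 hydroxyl, because the C5 hydroxyl is held in the hydrogen bond to C4=O. The fallback comes back to the route at 18.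

**Step 5.** The zincation of 7 may lose selectivity between C2–H and C6–H, and transmetalation to the hindered ortho-benzyloxy arylpalladium species may be slow. The fallback sets out from 6 and 5. Bromination of 6 with NBS at the enol α-carbon should give 2-bromo-3-hydroxy-4H-pyran-4-one F4, and O-methylation gives 2-bromo-3-methoxy-4H-pyran-4-one F5. Iodide 5 is converted by iodine–magnesium exchange and B(OMe)3 into [2,4-bis(benzyloxy)-5-methoxyphenyl]boronic acid F6. Suzuki coupling of F5 and F6 (Pd(PPh3)4, K2CO3, dioxane/water) comes back to the route at 9.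

**Step 6.** Over-reduction of 10 and hydrolysis of the vinylogous methyl ester during the acid transposition may erode the yield of the small, water-sensitive dione 12. The fallback sets out from 10. After the same hydride addition the hydrolysis is driven to completion in aqueous HCl to give crystalline 3-hydroxycyclobut-3-ene-1,2-dione (semisquaric acid) F7, which is isolated and O-methylated with Me3SiCHN2 in toluene/MeOH. It comes back to the route at 12.

**Step 8.** Over-reduction of the pyrone C2=C3 bond, or incomplete cleavage of the hindered C2' benzyl ether, may occur. The fallback sets out from 18 and replaces hydrogenolysis by Lewis acid cleavage of the benzyl ethers with BCl3 and pentamethylbenzene as cation scavenger in CH2Cl2 at −78 °C, conditions under which aryl methyl ethers should persist. It comes back to the route at 19 and makes no new compound.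

## Further compounds

F1 | step 7 | 2-[2,4-bis(benzyloxy)-5-methoxyphenyl]-6-iodo-3-methoxy-4H-pyran-4-one | COc1cc(-c2oc(I)cc(=O)c2OC)c(OCc2ccccc2)cc1OCc1ccccc1
F2 | step 7 | 2-[2,4-bis(benzyloxy)-5-methoxyphenyl]-6-(1-hydroxy-2-methoxy-4-oxocyclobut-2-en-1-yl)-3-methoxy-4H-pyran-4-one (racemic) | COC1=CC(=O)C1(O)c1cc(=O)c(OC)c(-c2cc(OC)c(OCc3ccccc3)cc2OCc2ccccc2)o1
F3 | step 7 | 2-[2,4-bis(benzyloxy)-5-methoxyphenyl]-5,8-dihydroxy-3,7-dimethoxy-4H-chromen-4-one | COc1cc(-c2oc3c(O)c(OC)cc(O)c3c(=O)c2OC)c(OCc2ccccc2)cc1OCc1ccccc1
F4 | step 5 | 2-bromo-3-hydroxy-4H-pyran-4-one | O=c1ccoc(Br)c1O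
F5 | step 5 | 2-bromo-3-methoxy-4H-pyran-4-one | COc1c(Br)occc1=O
F6 | step 5 | [2,4-bis(benzyloxy)-5-methoxyphenyl]boronic acid | COc1cc(B(O)O)c(OCc2ccccc2)cc1OCc1ccccc1
F7 | step 6 | 3-hydroxycyclobut-3-ene-1,2-dione (semisquaric acid) | O=C1C=C(O)C1=O
F0 | step 8 | none | none
A1 | alternative 1 | 1-(2-hydroxy-3,4,6-trimethoxyphenyl)-2-methoxyethan-1-one | COCC(=O)c1c(O)c(OC)c(OC)cc1OC
A2 | alternative 1 | 1-[2,4-bis(benzyloxy)-5-methoxyphenyl]-3-(2-hydroxy-3,4,6-trimethoxyphenyl)-2-methoxypropane-1,3-dione (racemic) | COC(C(=O)c1c(O)c(OC)c(OC)cc1OC)C(=O)c1cc(OC)c(OCc2ccccc2)cc1OCc1ccccc1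
A3 | alternative 1 | 2-[2,4-bis(benzyloxy)-5-methoxyphenyl]-3,5,7,8-tetramethoxy-4H-chromen-4-one | COc1cc(-c2oc3c(OC)c(OC)cc(OC)c3c(=O)c2OC)c(OCc2ccccc2)cc1OCc1ccccc1
A4 | alternative 2 | 1-(2-hydroxy-3,4,6-trimethoxyphenyl)ethan-1-one | CC(=O)c1c(O)c(OC)c(OC)cc1OC
A5 | alternative 2 | (E)-3-[2,4-bis(benzyloxy)-5-methoxyphenyl]-1-(2-hydroxy-3,4,6-trimethoxyphenyl)prop-2-en-1-one | COc1cc(/C=C/C(=O)c2c(O)c(OC)c(OC)cc2OC)c(OCc2ccccc2)cc1OCc1ccccc1
A6 | alternative 2 | 2-[2,4-bis(benzyloxy)-5-methoxyphenyl]-3-hydroxy-5,7,8-trimethoxy-4H-chromen-4-one | COc1cc(-c2oc3c(OC)c(OC)cc(OC)c3c(=O)c2O)c(OCc2ccccc2)cc1OCc1ccccc1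
A7 | alternative 2 | (Z)-2-[2,4-bis(benzyloxy)-5-methoxybenzylidene]-4,6,7-trimethoxybenzofuran-3(2H)-one | COc1cc(OC)c2c(c1OC)O/C(=C\c1cc(OC)c(OCc3ccccc3)cc1OCc1ccccc1)C2=O
A8 | alternative 3 | 3,5,7,8-tetramethoxy-4H-chromen-4-one | COc1cc(OC)c2c(=O)c(OC)coc2c1OC
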